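**Retrosynthetic overview**
1. All carbons come from 3',4',5'-trimethoxyacetophenone (1) and methyl 3,4,5-trimethoxybenzoate (2); one Claisen C–C bond gives the symmetrical diketone 3.
2. Key disconnection, O1–C8a of ring C: flavone 4 is traced back to 3 by a dehydrogenative aryl C–H/enol O–H coupling. The symmetry of 3 removes any regiochemical choice.
3. Final disconnection, C5–O of ring A: carbonyl-directed C–H oxygenation of 4, through aryl trifluoroacetate 5, gives Gardenin A (6).
4. Ring order: rings A and B are bought as benzene rings; ring C (the pyranone) is the only ring built, in step 2.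

Assumption: Gardenin A has no stereocentre and no configurationally stable axis, so it is achiral; the SMILES given is the single species to be made and no step needs stereocontrol.

**Route**

Step 1
Reactants: 1 3',4',5'-trimethoxyacetophenone; 2 methyl 3,4,5-trimethoxybenzoate
Product: 3 1,3-bis(3,4,5-trimethoxyphenyl)propane-1,3-dione
Conditions: NaH (2.5 equiv), THF, reflux, 6 h; then 1 M HCl, 0 °C
Reagents that add atoms: none
Why: Crossed Claisen condensation, in which the sodium enolate of 1 acylates the non-enolisable ester 2 and irreversible deprotonation of the 1,3-diketone pulls the equilibrium forward, so 2 cannot self-condense and 3 is released as its chelated enol on acidification; no stereocentre is formed.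

Step 2
Reactants: 3 1,3-bis(3,4,5-trimethoxyphenyl)propane-1,3-dione
Product: 4 6,7,8-trimethoxy-2-(3,4,5-trimethoxyphenyl)-4H-chromen-4-one
Conditions: constant-current electrolysis (8 mA, 2.4 F/mol), undivided cell, graphite anode, Pt cathode, nBu4NPF6 (0.1 M), dry HFIP/CH2Cl2 4:1, 0.02 M, rt, N2
Reagents that add atoms: none
Why: Proposed new method: anodic one-electron oxidation of the electron-rich enol/trimethoxyaryl π-system of 3 in HFIP (which opens the enol chelate by hydrogen bonding, stabilises radical cations and is too weakly nucleophilic to trap them) gives a radical cation that the enol oxygen attacks at the aroyl ortho carbon, the only site that closes a six-membered ring and one that is para to the 5-methoxy and ortho to the 3-methoxy group, after which loss of a second electron and two protons (reduced to H2 at the cathode) rearomatises to the chromone, with the symmetry of 3 making both aryl rings equivalent and the product carrying no tethered nucleophile; the closest known reaction types are the dehydrogenative C(sp2)–H/O–H lactonisation of biaryl-2-carboxylic acids to benzocoumarins and the FeCl3-mediated oxidative C–O ring closure of α-aryl 1,3-dicarbonyls to benzofurans, neither of which has been shown for closing a flavone pyranone onto an acyl-bearing ring of a 1,3-diaryl-1,3-diketone; no stereocentre is formed.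

Step 3
Reactants: 4 6,7,8-trimethoxy-2-(3,4,5-trimethoxyphenyl)-4H-chromen-4-one
Product: 6 Gardenin A (5-hydroxy-6,7,8-trimethoxy-2-(3,4,5-trimethoxyphenyl)-4H-chromen-4-one), via aryl trifluoroacetate 5 (not isolated)
Conditions: [RuCl2(p-cymene)]2 (5 mol%), PhI(OCOCF3)2 (2.0 equiv), CF3CO2H/(CF3CO)2O 9:1, 80 °C, 3 h; then H2O/THF, rt
Reagents that add atoms: phenyliodine bis(trifluoroacetate), O=C(OI(OC(=O)C(F)(F)F)c1ccccc1)C(F)(F)F
Why: Ketone-directed C–H oxygenation, established for flavones and chromones, in which the C4 carbonyl binds divalent ruthenium so that carboxylate-assisted metalation can reach only the peri C5–H (five-membered ruthenacycle), oxidation by the trivalent iodine reagent to tetravalent ruthenium and C–O reductive elimination give trifluoroacetate 5, which is shielded from over-oxidation until water cleaves it to the chelated 5-OH; no stereocentre is formed.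

**Compound list**
1 | 3',4',5'-trimethoxyacetophenone (1-(3,4,5-trimethoxyphenyl)ethan-1-one) | CC(=O)c1cc(OC)c(OC)c(OC)c1 | starting material
2 | methyl 3,4,5-trimethoxybenzoate | COC(=O)c1cc(OC)c(OC)c(OC)c1 | starting material
3 | 1,3-bis(3,4,5-trimethoxyphenyl)propane-1,3-dione (symmetrical; chelated enol in solution; achiral) | COc1cc(C(=O)CC(=O)c2cc(OC)c(OC)c(OC)c2)cc(OC)c1OC | intermediate
4 | 6,7,8-trimethoxy-2-(3,4,5-trimethoxyphenyl)-4H-chromen-4-one (achiral) | COc1cc(-c2cc(=O)c3cc(OC)c(OC)c(OC)c3o2)cc(OC)c1OC | intermediate
5 | 6,7,8-trimethoxy-4-oxo-2-(3,4,5-trimethoxyphenyl)-4H-chromen-5-yl trifluoroacetate (achiral) | COc1cc(-c2cc(=O)c3c(OC(=O)C(F)(F)F)c(OC)c(OC)c(OC)c3o2)cc(OC)c1OC | intermediate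
6 | Gardenin A, 5-hydroxy-6,7,8-trimethoxy-2-(3,4,5-trimethoxyphenyl)-4H-chromen-4-one (achiral) | COc1cc(-c2cc(=O)c3c(O)c(OC)c(OC)c(OC)c3o2)cc(OC)c1OC | target

**Totals**
Total step count: 3. Longest linear sequence: 3 steps (1 and 2 → 3 → 4 → 6).

**Steps most likely to fail, with fallbacks**

Step 2 (the proposed new cyclisation) is the most likely to fail. The radical cation may dimerise at the central carbon, couple intermolecularly, or be over-oxidised to quinones if water is present. The fallback uses known chemistry, sets out from 2 (with 1) and comes back at 4. Ester 2 is brominated with NBS in MeCN at the ring position ortho to the ester to give methyl 2-bromo-3,4,5-trimethoxybenzoate F1. Claisen condensation of F1 with 1 (NaH, THF, reflux; HCl quench) gives 1-(2-bromo-3,4,5-trimethoxyphenyl)-3-(3,4,5-trimethoxyphenyl)propane-1,3-dione F2. The enolate oxygen of F2 then displaces the bromide in an intramolecular Ullmann-type O-arylation (CuI 10 mol%, 1,10-phenanthroline, K2CO3, DMF, 110 °C), which closes ring C at the same O1–C8a bond and delivers 4.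

Step 3 is the second risk. The hexamethoxy substrate is very electron-rich, so the trivalent iodine oxidant may attack the arene rings, and the 6-methoxy group crowds C5. The fallback abandons C–H oxygenation for the classical selective 5-O-demethylation; it sets out from 2 and comes back at 6. The purchased building block 2'-hydroxy-3',4',5',6'-tetramethoxyacetophenone F3 (a catalogue compound, but not a cheap one) is condensed with 2 (NaH, THF, reflux) to the diketone 1-(2-hydroxy-3,4,5,6-tetramethoxyphenyl)-3-(3,4,5-trimethoxyphenyl)propane-1,3-dione F4. F4 is not isolated but cyclodehydrated (cat. H2SO4, AcOH, 100 °C) to 5,6,7,8-tetramethoxy-2-(3,4,5-trimethoxyphenyl)-4H-chromen-4-one F5. Chelation-controlled cleavage of the 5-methyl ether alone (BCl3 1.5 equiv, CH2Cl2, −78 to 0 °C) then gives 6.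

Step 1 is the least risky. Possible problems are incomplete conversion or aldol self-condensation of 1. The fallback replaces acylation by aldol addition and oxidation; it sets out from 1 and comes back at 3. The lithium enolate of 1 (LiN(iPr)2, THF, −78 °C) is added to purchased 3,4,5-trimethoxybenzaldehyde F6 and quenched cold to give racemic 3-hydroxy-1,3-bis(3,4,5-trimethoxyphenyl)propan-1-one F7. Oxidation of F7 with IBX (EtOAc, 80 °C) removes its stereocentre and gives 3.

**Further compounds**
F1 | step 2 | methyl 2-bromo-3,4,5-trimethoxybenzoate | COC(=O)c1cc(OC)c(OC)c(OC)c1Br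
F2 | step 2 | 1-(2-bromo-3,4,5-trimethoxyphenyl)-3-(3,4,5-trimethoxyphenyl)propane-1,3-dione | COc1cc(C(=O)CC(=O)c2cc(OC)c(OC)c(OC)c2Br)cc(OC)c1OC
F3 | step 3 | 2'-hydroxy-3',4',5',6'-tetramethoxyacetophenone (purchased building block) | CC(=O)c1c(O)c(OC)c(OC)c(OC)c1OC
F4 | step 3 | 1-(2-hydroxy-3,4,5,6-tetramethoxyphenyl)-3-(3,4,5-trimethoxyphenyl)propane-1,3-dione | COc1cc(C(=O)CC(=O)c2c(O)c(OC)c(OC)c(OC)c2OC)cc(OC)c1OC
F5 | step 3 | 5,6,7,8-tetramethoxy-2-(3,4,5-trimethoxyphenyl)-4H-chromen-4-one | COc1cc(-c2cc(=O)c3c(OC)c(OC)c(OC)c(OC)c3o2)cc(OC)c1OC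
F6 | step 1 | 3,4,5-trimethoxybenzaldehyde (purchased building block) | COc1cc(C=O)cc(OC)c1OC
F7 | step 1 | 3-hydroxy-1,3-bis(3,4,5-trimethoxyphenyl)propan-1-one (racemic) | COc1cc(C(O)CC(=O)c2cc(OC)c(OC)c(OC)c2)cc(OC)c1OC
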